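**Retrosynthetic overview**
- The target comes from its 6-deoxy-7-ketone (late C6 enolate hydroxylation), the ketone from a 7β-silyl ether, and the 2,3-dihydrofuran from a spiro γ-lactone (chemoselective lactone-to-lactol reduction, then dehydration).
- Key disconnection, C9–C11 together with O9–C13: the samarium ketyl of a cis-decalin C9 ketone adds 1,6 to 4-vinylbutenolide, and the C9 alkoxide then closes the tetrahydrofuran by oxa-Michael addition.
- The cis-decalin ketone comes from a Δ5-octalin: H-5 by hydroxyl-directed hydrogenation, the C7 oxygen by allylic oxidation, the 3β,19-diacetate by hydride reduction of a C3 ketone/C4 ester.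
- The Δ5 keto ester comes from a Robinson-annulation enone ester by one-pot dianion double methylation (C8, then C4); the enone ester comes from 2-methylcyclohexane-1,3-dione and Nazarov reagent.
- Ring order: ring B (the dione), ring A (annulation), spiro tetrahydrofuran plus γ-lactone (key cascade), 2,3-dihydrofuran (from the lactone).

Assumption: the SMILES is taken literally, so H-5 is cis to the C10 methyl (cis-fused decalin, 5R); locants follow labdane numbering (decalin C1–C10, C17 on C8, C18/C19 = α-methyl/β-CH2O on C4, C20 on C10, side chain C11–C16; β = the face of the C10 methyl).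

Step 1
Reactants: 1 2-methylcyclohexane-1,3-dione; 2 methyl 3-oxopent-4-enoate (Nazarov reagent)
Product: 4 methyl (4aS)-4a-methyl-2,5-dioxo-2,3,4,4a,5,6,7,8-octahydronaphthalene-1-carboxylate, via triketone 3 (not isolated)
Conditions: Et3N (5 mol %), EtOAc, rt; then L-phenylalanine (1 equiv), (1S)-(+)-camphor-10-sulfonic acid (0.5 equiv), DMF, 40–60 °C
Reagents that add atoms: none
Why: Michael addition followed by an amino-acid-mediated Hajos–Parrish–Eder–Sauer–Wiechert aldol condensation (asymmetric Robinson annulation), in which the L-amino-acid enamine of the β-keto ester chain attacks one enantiotopic ring carbonyl and sets C10 as S, the same sense as in (S)-Wieland–Miescher ketone.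

Step 2
Reactants: 4 methyl (4aS)-4a-methyl-2,5-dioxo-2,3,4,4a,5,6,7,8-octahydronaphthalene-1-carboxylate
Product: 7 methyl (1R,4aS,6R)-1,4a,6-trimethyl-2,5-dioxo-1,2,3,4,4a,5,6,7-octahydronaphthalene-1-carboxylate, via sodium dienolate 5 (not isolated), via sodium lithium dianion 6 (not isolated)
Conditions: NaH (1.0 equiv), THF, 0 °C; LiN(i-Pr)2 (1.05 equiv), −78 °C; MeI (1.0 equiv), −78 °C; then MeI (3 equiv), DMPU, −78 °C → rt
Reagents that add atoms: iodomethane, CI
Why: Dianion alkylation following Hauser's rule, in which the last-formed C8 ketone enolate is methylated first (anti to the angular methyl, giving the equatorial 8α-methyl, with no base left strong enough for a second C8 alkylation) and the stabilised dienolate, which meanwhile protects the C3 ketone, is then C-methylated at C4 (deconjugative α-alkylation) from the α-face anti to the C10 methyl, so the ester ends up β (C19) and the alkene moves to C5=C6.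

Step 3
Reactants: 7 methyl (1R,4aS,6R)-1,4a,6-trimethyl-2,5-dioxo-1,2,3,4,4a,5,6,7-octahydronaphthalene-1-carboxylate
Product: 8 Δ5-triol 4β-(hydroxymethyl)-4α,8α,10β-trimethyl-Δ5-octalin-3β,9β-diol
Conditions: LiAlH4 (excess), THF, 0 °C → rt; Fieser work-up
Reagents that add atoms: none
Why: Exhaustive hydride reduction in which hydride reaches C3 and C9 axially from the α-face (anti to the C10 methyl and the 4β-carbon substituent) to give the equatorial 3β- and 9β-alcohols (C9 is reoxidised later) while the ester becomes the C19 carbinol.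

Step 4
Reactants: 8 Δ5-triol 4β-(hydroxymethyl)-4α,8α,10β-trimethyl-Δ5-octalin-3β,9β-diol
Product: 9 3β,19-diacetoxy-4α,8α,10β-trimethyl-Δ5-octalin-9β-ol
Conditions: Ac2O (2.2 equiv), pyridine, 0 °C → rt (no DMAP)
Reagents that add atoms: acetic anhydride, CC(=O)OC(C)=O
Why: Sterically controlled acylation, in which the primary 19-OH and the 3β-OH are acetylated while the 9β-OH, flanked by the quaternary C10 and the methyl-bearing C8, stays free.

Step 5
Reactants: 9 3β,19-diacetoxy-4α,8α,10β-trimethyl-Δ5-octalin-9β-ol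
Product: 10 3β,19-diacetoxy-9β-hydroxy-4α,8α,10β-trimethyl-Δ5-octalin-7-one
Conditions: Rh2(cap)4 (cap = caprolactamate, 1 mol %), t-BuOOH (70% aq, 5 equiv), NaHCO3, ClCH2CH2Cl, 40 °C
Reagents that add atoms: tert-butyl hydroperoxide, CC(C)(C)OO
Why: Doyle-type allylic C–H oxidation, where C7 is the only allylic CH2 because C4 and C10 are quaternary, and the saturated secondary 9-OH is not oxidised by the tert-butylperoxy radical chain.

Step 6
Reactants: 10 3β,19-diacetoxy-9β-hydroxy-4α,8α,10β-trimethyl-Δ5-octalin-7-one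
Product: 11 3β,19-diacetoxy-4α,8α,10β-trimethyl-Δ5-octalin-7β,9β-diol
Conditions: NaBH4, CeCl3·7H2O, MeOH, −20 °C
Reagents that add atoms: none
Why: Luche 1,2-reduction with axial hydride delivery from the α-face (anti to the C10 methyl), giving the equatorial 7β-allylic alcohol as with 7-oxo-Δ5-steroids.

Step 7
Reactants: 11 3β,19-diacetoxy-4α,8α,10β-trimethyl-Δ5-octalin-7β,9β-diol
Product: 12 3β,19-diacetoxy-4α,8α,10β-trimethyl-5β-decalin-7β,9β-diol (cis-fused)
Conditions: H2 (1–3 bar), [Ir(cod)(PCy3)(py)]PF6 (5–10 mol %), CH2Cl2, rt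
Reagents that add atoms: none
Why: Hydroxyl-directed homogeneous hydrogenation (Crabtree–Stork type), in which iridium bound to the allylic 7β-OH (helped by the homoallylic 9β-OH) delivers H2 to the β-face of C5=C6 and sets H-5 β, the cis ring fusion that undirected α-face hydrogenation would not give.

Step 8
Reactants: 12 3β,19-diacetoxy-4α,8α,10β-trimethyl-5β-decalin-7β,9β-diol
Product: 13 3β,19-diacetoxy-7β-(triethylsilyloxy)-4α,8α,10β-trimethyl-5β-decalin-9β-ol
Conditions: Et3SiCl (1.05 equiv), imidazole, CH2Cl2, −20 °C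
Reagents that add atoms: chlorotriethylsilane, CC[Si](Cl)(CC)CC
Why: Selective silylation of the less hindered 7β-OH, the 9β-OH next to the quaternary C10 reacting much more slowly.

Step 9
Reactants: 13 3β,19-diacetoxy-7β-(triethylsilyloxy)-4α,8α,10β-trimethyl-5β-decalin-9β-ol
Product: 14 3β,19-diacetoxy-7β-(triethylsilyloxy)-4α,8α,10β-trimethyl-5β-decalin-9-one
Conditions: Dess–Martin periodinane, NaHCO3, CH2Cl2, 0 °C → rt
Reagents that add atoms: none
Why: Buffered Dess–Martin oxidation of the hindered 9-OH regenerates the C9 ketone under non-epimerising conditions, so C8 is untouched and the β-silyloxy group is not eliminated.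

Step 10
Reactants: 15 4-bromofuran-2(5H)-one; 16 tributyl(vinyl)stannane
Product: 17 4-vinylfuran-2(5H)-one
Conditions: Pd(PPh3)4 (5 mol %), toluene, 80 °C (trace BHT); used fresh
Reagents that add atoms: none
Why: Stille cross-coupling, the β-bromo butenolide being a vinylogous acyl bromide that adds oxidatively to zerovalent palladium with ease.

Step 11
Reactants: 14 3β,19-diacetoxy-7β-(triethylsilyloxy)-4α,8α,10β-trimethyl-5β-decalin-9-one; 17 4-vinylfuran-2(5H)-one
Product: 19 bis-spiro lactone 3β,19-diacetoxy-7β-(triethylsilyloxy)-9α,13R-epoxy-5β-labdan-15,16-olide, via hydroxy butenolide 18 (not isolated)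
Conditions: SmI2 (3 equiv), t-BuOH (2 equiv), THF, −78 → 0 °C, slow addition of 17 (1.5 equiv); then DBU (0.3 equiv), rt
Reagents that add atoms: none
Why: Proposed new method: SmI2 turns the C9 carbonyl into a ketyl, a nucleophilic (polarity-reversed) carbonyl carbon, which adds 1,6 to the terminal vinyl carbon C11 of dienoate 17 so that two normally electrophilic carbons are joined, the dienolate radical is reduced and protonated, and DBU then conjugates the butenolide and triggers 5-exo oxa-Michael addition of the C9 alkoxide to C13; the closest known reaction is the Fukuzawa–Inanaga SmI2 ketone–acrylate spirolactonisation of hindered cyclic ketones, here extended vinylogously; the C–C bond should form on the convex β-face because ring A (C4 with its α-methyl) folded under ring B blocks the α-face, giving C11 β and O9 α (9R), and in the ring closure the flat C14–H edge of the butenolide should face the bulky C10 side and the C16 methylene the C8 side, so 13R is expected as the major, separable epimer, with the minor one re-equilibrated with DBU.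

Step 12
Reactants: 19 bis-spiro lactone 3β,19-diacetoxy-7β-(triethylsilyloxy)-9α,13R-epoxy-5β-labdan-15,16-olide
Product: 20 lactol 3β,19-diacetoxy-7β-(triethylsilyloxy)-9α,13R;15,16-diepoxy-5β-labdan-15-ol (anomer mixture)
Conditions: disiamylborane [(Me2CHCHMe)2BH, 3 equiv, from BH3·THF and 2-methylbut-2-ene], THF, 0 °C → rt; then H2O
Reagents that add atoms: none
Why: Brown's disiamylborane reduces γ-lactones to lactols but leaves acetates and silyl ethers alone, as in the reduction of acylated aldonolactones.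

Step 13
Reactants: 20 lactol 3β,19-diacetoxy-7β-(triethylsilyloxy)-9α,13R;15,16-diepoxy-5β-labdan-15-ol
Product: 22 3β,19-diacetoxy-7β-(triethylsilyloxy)-9α,13R;15,16-diepoxy-5β-labd-14-ene, via lactol mesylate 21 (not isolated)
Conditions: MsCl (1.5 equiv), Et3N (5 equiv), CH2Cl2, −40 °C → rt
Reagents that add atoms: none
Why: Glycal-type lactol dehydration (anomeric mesylation, then amine-induced elimination) gives the 2,3-dihydrofuran, since only C14 carries β-hydrogens and the basic medium avoids acid-induced opening of the spiro ether to the furan.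

Step 14
Reactants: 22 3β,19-diacetoxy-7β-(triethylsilyloxy)-9α,13R;15,16-diepoxy-5β-labd-14-ene
Product: 23 3β,19-diacetoxy-9α,13R;15,16-diepoxy-5β-labd-14-en-7β-ol
Conditions: Bu4NF (1.5 equiv), AcOH (1.5 equiv), THF, 0 °C
Reagents that add atoms: none
Why: Buffered fluoride desilylation removes the triethylsilyl ether while sparing the acetates and the acid-labile spiro enol ether.

Step 15
Reactants: 23 3β,19-diacetoxy-9α,13R;15,16-diepoxy-5β-labd-14-en-7β-ol
Product: 24 3β,19-diacetoxy-9α,13R;15,16-diepoxy-5β-labd-14-en-7-one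
Conditions: Dess–Martin periodinane, pyridine, CH2Cl2, 0 °C
Reagents that add atoms: none
Why: Dess–Martin oxidation buffered with pyridine gives the C7 ketone without acid or base, so the enol ether survives, C8 is not epimerised and the β-alkoxy ketone is not eliminated.

Step 16
Reactants: 24 3β,19-diacetoxy-9α,13R;15,16-diepoxy-5β-labd-14-en-7-one
Product: 26 target (3S,4S,5R,6S,8S,9R,10S,13R)-3,19-diacetoxy-6-hydroxy-9,13;15,16-diepoxylabd-14-en-7-one, via lithium enolate 25 (not isolated)
Conditions: LiN(SiMe3)2 (1.1 equiv), THF, −78 °C; 2-(phenylsulfonyl)-3-phenyloxaziridine (1.3 equiv), −78 °C; pH 7 buffer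
Reagents that add atoms: 2-(phenylsulfonyl)-3-phenyloxaziridine (Davis oxaziridine), O=S(=O)(c1ccccc1)N1OC1c1ccccc1
Why: Kinetic enolisation at the C6 methylene (ketone before acetate, CH2 before the tertiary C8–H) followed by Davis oxaziridine hydroxylation, the oxidant approaching the enolate on the β-face, anti to the quaternary C4 and syn to H-5, to give the 6β-alcohol.

**Compound list**
1 | 2-methylcyclohexane-1,3-dione | CC1C(=O)CCCC1=O | starting material
2 | methyl 3-oxopent-4-enoate (Nazarov reagent) | COC(=O)CC(=O)C=C | starting material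
3 | triketone, methyl 5-(1-methyl-2,6-dioxocyclohexyl)-3-oxopentanoate | COC(=O)CC(=O)CCC1(C)C(=O)CCCC1=O | intermediate
4 | methyl (4aS)-4a-methyl-2,5-dioxo-2,3,4,4a,5,6,7,8-octahydronaphthalene-1-carboxylate | COC(=O)C1=C2CCCC(=O)[C@@]2(C)CCC1=O | intermediate
5 | sodium dienolate of 4 (O–C3=C4–C5=C6) | COC(=O)C1=C([O-])CC[C@@]2(C)C1=CCCC2=O.[Na+] | intermediate
6 | sodium lithium dianion of 4 (dienolate plus C8=C9 enolate) | COC(=O)C1=C([O-])CC[C@@]2(C)C1=CCC=C2[O-].[Na+].[Li+] | intermediate
7 | methyl (1R,4aS,6R)-1,4a,6-trimethyl-2,5-dioxo-1,2,3,4,4a,5,6,7-octahydronaphthalene-1-carboxylate (4β-ester, 4α,8α-dimethyl, Δ5) | COC(=O)[C@@]1(C)C(=O)CC[C@@]2(C)C1=CC[C@@H](C)C2=O | intermediate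
8 | Δ5-triol, 4β-(hydroxymethyl)-4α,8α,10β-trimethyl-Δ5-octalin-3β,9β-diol | OC[C@@]1(C)[C@@H](O)CC[C@@]2(C)C1=CC[C@@H](C)[C@@H]2O | intermediate
9 | 3β,19-diacetoxy-4α,8α,10β-trimethyl-Δ5-octalin-9β-ol | CC(=O)OC[C@@]1(C)[C@@H](OC(C)=O)CC[C@@]2(C)C1=CC[C@@H](C)[C@@H]2O | intermediate
10 | 3β,19-diacetoxy-9β-hydroxy-4α,8α,10β-trimethyl-Δ5-octalin-7-one | CC(=O)OC[C@@]1(C)[C@@H](OC(C)=O)CC[C@@]2(C)C1=CC(=O)[C@@H](C)[C@@H]2O | intermediate
11 | 3β,19-diacetoxy-4α,8α,10β-trimethyl-Δ5-octalin-7β,9β-diol | CC(=O)OC[C@@]1(C)[C@@H](OC(C)=O)CC[C@@]2(C)C1=C[C@H](O)[C@@H](C)[C@@H]2O | intermediate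
12 | 3β,19-diacetoxy-4α,8α,10β-trimethyl-5β-decalin-7β,9β-diol (cis-fused) | CC(=O)OC[C@@]1(C)[C@@H](OC(C)=O)CC[C@@]2(C)[C@@H]1C[C@H](O)[C@@H](C)[C@@H]2O | intermediate
13 | 3β,19-diacetoxy-7β-(triethylsilyloxy)-4α,8α,10β-trimethyl-5β-decalin-9β-ol | CC(=O)OC[C@@]1(C)[C@@H](OC(C)=O)CC[C@@]2(C)[C@@H]1C[C@H](O[Si](CC)(CC)CC)[C@@H](C)[C@@H]2O | intermediate
14 | 3β,19-diacetoxy-7β-(triethylsilyloxy)-4α,8α,10β-trimethyl-5β-decalin-9-one | CC(=O)OC[C@@]1(C)[C@@H](OC(C)=O)CC[C@@]2(C)[C@@H]1C[C@H](O[Si](CC)(CC)CC)[C@@H](C)C2=O | intermediate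
15 | 4-bromofuran-2(5H)-one | BrC1=CC(=O)OC1 | starting material
16 | tributyl(vinyl)stannane | C=C[Sn](CCCC)(CCCC)CCCC | starting material
17 | 4-vinylfuran-2(5H)-one | C=CC1=CC(=O)OC1 | intermediate
18 | hydroxy butenolide (14 with 9α-OH and a 9β-[2-(5-oxo-2,5-dihydrofuran-3-yl)ethyl] chain) | CC(=O)OC[C@@]1(C)[C@@H](OC(C)=O)CC[C@@]2(C)[C@@H]1C[C@H](O[Si](CC)(CC)CC)[C@@H](C)[C@]2(O)CCC1=CC(=O)OC1 | intermediate
19 | bis-spiro lactone, 3β,19-diacetoxy-7β-(triethylsilyloxy)-9α,13R-epoxy-5β-labdan-15,16-olide | CC(=O)OC[C@@]1(C)[C@@H](OC(C)=O)CC[C@@]2(C)[C@@H]1C[C@H](O[Si](CC)(CC)CC)[C@@H](C)[C@]21CC[C@]2(CC(=O)OC2)O1 | intermediate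
20 | lactol, 3β,19-diacetoxy-7β-(triethylsilyloxy)-9α,13R;15,16-diepoxy-5β-labdan-15-ol (anomer mixture) | CC(=O)OC[C@@]1(C)[C@@H](OC(C)=O)CC[C@@]2(C)[C@@H]1C[C@H](O[Si](CC)(CC)CC)[C@@H](C)[C@]21CC[C@]2(CC(O)OC2)O1 | intermediate
21 | lactol mesylate (15-methanesulfonate of 20) | CC(=O)OC[C@@]1(C)[C@@H](OC(C)=O)CC[C@@]2(C)[C@@H]1C[C@H](O[Si](CC)(CC)CC)[C@@H](C)[C@]21CC[C@]2(CC(OS(C)(=O)=O)OC2)O1 | intermediate
22 | 3β,19-diacetoxy-7β-(triethylsilyloxy)-9α,13R;15,16-diepoxy-5β-labd-14-ene | CC(=O)OC[C@@]1(C)[C@@H](OC(C)=O)CC[C@@]2(C)[C@@H]1C[C@H](O[Si](CC)(CC)CC)[C@@H](C)[C@]21CC[C@]2(C=COC2)O1 | intermediate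
23 | 3β,19-diacetoxy-9α,13R;15,16-diepoxy-5β-labd-14-en-7β-ol | CC(=O)OC[C@@]1(C)[C@@H](OC(C)=O)CC[C@@]2(C)[C@@H]1C[C@H](O)[C@@H](C)[C@]21CC[C@]2(C=COC2)O1 | intermediate
24 | 3β,19-diacetoxy-9α,13R;15,16-diepoxy-5β-labd-14-en-7-one | CC(=O)OC[C@@]1(C)[C@@H](OC(C)=O)CC[C@@]2(C)[C@@H]1CC(=O)[C@@H](C)[C@]21CC[C@]2(C=COC2)O1 | intermediate
25 | lithium C6=C7 enolate of 24 | CC(=O)OC[C@@]1(C)[C@@H](OC(C)=O)CC[C@@]2(C)[C@@H]1C=C([O-])[C@@H](C)[C@]21CC[C@]2(C=COC2)O1.[Li+] | intermediate
26 | (3S,4S,5R,6S,8S,9R,10S,13R)-3,19-diacetoxy-6-hydroxy-9,13;15,16-diepoxylabd-14-en-7-one (3β,19-diacetoxy, 6β-OH, 5β-H, 8α-methyl) | CC(=O)OC[C@@]1(C)[C@@H](OC(C)=O)CC[C@@]2(C)[C@@H]1[C@H](O)C(=O)[C@@H](C)[C@]21CC[C@]2(C=COC2)O1 | target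

**Step count**
Total steps: 16. Longest linear sequence: 15 (steps 1–9 and 11–16; step 10 makes the coupling partner).

**The three steps most likely to fail**

Step 11, the samarium cascade. The easily reduced vinylbutenolide may be reduced or dimerise instead of cross-coupling with the hindered ketyl, and the C13 selectivity may be low. The fallback sets out from 14 and returns at 19, and makes the two bonds separately. CH2=CHMgBr with CeCl3 (THF, −78 °C) adds to 14 from the same β-face to give the 9β-vinyl 9α-carbinol F1. 9-BBN-H (THF, rt) hydroborates the vinyl group to the B-alkyl-9-BBN borane F2. This is coupled in the same flask with bromobutenolide 15 [PdCl2(dppf) (5 mol %), K3PO4, THF/DMF/H2O, 50 °C, B-alkyl Suzuki–Miyaura coupling] to give hydroxy butenolide 18, this time isolated. DBU (CH2Cl2, rt) then closes 18 to 19.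

Step 16, the final hydroxylation. Deprotonation at C8 would open the 9,13-ether by β-elimination or epimerise C8, and the acetates and the α-ketol product are base-sensitive. The fallback sets out from 24 and returns at 26, and replaces the lithium enolate by enamine catalysis. D-Proline (30 mol %) and nitrosobenzene (CHCl3/DMSO, 0 °C) effect an α-aminoxylation at the less substituted C6, with catalyst and substrate both favouring the β-face, to give the 6β-(N-phenylaminooxy) ketone F3. CuSO4 (30 mol %) in MeOH at 0 °C then cleaves the N–O bond to give 26.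

Step 13, the lactol dehydration. Ionisation at C15 under mesylation conditions can go on to break the C13–O9 bond and aromatise to the 3-substituted furan. The fallback sets out from 20 and returns at 22, and uses a neutral syn-elimination instead. N-(Phenylseleno)phthalimide and PBu3 (THF, 0 °C) convert the lactol into the C15 phenyl selenide F4. NaIO4 with NaHCO3 (THF/H2O, 0 °C) gives the selenoxide F5. F5 eliminates at room temperature in the presence of Et3N and ethyl vinyl ether (selenenic acid scavenger) towards C14, the only β-carbon bearing hydrogen, to give 22.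

**Further compounds**
F1 | step 11 | 9β-vinyl 9α-carbinol, 3β,19-diacetoxy-7β-(triethylsilyloxy)-9β-vinyl-4α,8α,10β-trimethyl-5β-decalin-9α-ol | CC(=O)OC[C@@]1(C)[C@@H](OC(C)=O)CC[C@@]2(C)[C@@H]1C[C@H](O[Si](CC)(CC)CC)[C@@H](C)[C@]2(O)C=C
F2 | step 11 | B-alkyl-9-BBN borane (F1 with CH2CH2–B(9-BBN) in place of vinyl) | CC(=O)OC[C@@]1(C)[C@@H](OC(C)=O)CC[C@@]2(C)[C@@H]1C[C@H](O[Si](CC)(CC)CC)[C@@H](C)[C@]2(O)CCB1C2CCCC1CCC2
F3 | step 16 | 6β-(N-phenylaminooxy) ketone (24 with 6β-ONHPh) | CC(=O)OC[C@@]1(C)[C@@H](OC(C)=O)CC[C@@]2(C)[C@@H]1[C@H](ONc1ccccc1)C(=O)[C@@H](C)[C@]21CC[C@]2(C=COC2)O1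
F4 | step 13 | C15 phenyl selenide (20 with SePh in place of the lactol OH) | CC(=O)OC[C@@]1(C)[C@@H](OC(C)=O)CC[C@@]2(C)[C@@H]1C[C@H](O[Si](CC)(CC)CC)[C@@H](C)[C@]21CC[C@]2(CC([Se]c3ccccc3)OC2)O1
F5 | step 13 | C15 phenyl selenoxide of F4 | CC(=O)OC[C@@]1(C)[C@@H](OC(C)=O)CC[C@@]2(C)[C@@H]1C[C@H](O[Si](CC)(CC)CC)[C@@H](C)[C@]21CC[C@]2(CC([Se](=O)c3ccccc3)OC2)O1
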